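The north-west flask cannot have stopped for want of coupling partner: by the ledger below, 6.42 mM of it stands unspent.

in all of them: starting material 20 mM; free catalyst 68 µM
- north-west: coupling partner 10 mM; capture agent 0.40 mM; temperature 50 °C; the very flask that is asked about, followed so far
- north-east: coupling partner 10 mM; capture agent 0.40 mM; temperature 45 °C; run made earlier
- flask: coupling partner 10.0 mM; capture agent 0.400 mM; temperature 50 °C; time 30 h

| run | time / h | product / % | starting material / % |
|---|---|---|---|
| north-west | 4.00 | 8.9 | 91.2 |
| north-west | 10.0 | 14.1 | 85.7 |
| north-west | 20.0 | 17.3 | 82.6 |
| north-west | 30.0 | 17.9 | 82.5 |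
| north-east | 4.00 | 5.9 | 93.9 |
| north-east | 10.0 | 10.8 | 89.4 |
| north-east | 20.0 | 13.7 | 86.2 |
| north-east | 30.0 | 14.7 | 85.6 |

(readings scatter by 0.3 percentage points)

- noon: at 30 h take out 90 % of the product then present, then wait 10 h
- spring: at 30 h add coupling partner, 50.0 % of the amount charged, then wait 10 h
- dusk: change nothing and wait 10 h more
- winter: at 30 h raise the temperature by 15 K, then wait 10 h
- autumn: at 30 h add free catalyst, 100 % of the amount charged, then wait 10 h

- product that was removed still counts
- the numbers in the tables scatter with a standard deviation of 0.3 percentage points
- additions bring no volume worth counting

* product, in percent of the starting material first charged, at 30 h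
* the remedy with the largest gain of product, or "none" below 2 percentage points (noon / spring / dusk / winter / autumn / none)
* product present, with what was taken out counted in, in percent of the starting material first charged, after noon
* product present, with what was taken out counted in, in percent of the starting material first charged, after winter

The ledger of the north-west flask, reckoned here, takes one coupling partner per product.

1. Charge: 10.0 mM of coupling partner meets 20 mM of starting material, so, taken one to one, coupling partner is the limiting reagent of the charge.

2. Product: the reading of 17.9 % at 30.0 h books 3.58 mM. With the starting material read beside it, the balance comes to 100 %, so no side entry shows.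

3. Remainder: 6.42 mM stays in the flask, more than product has taken.

4. Stall: the last 10 h added 0.6 percentage points, and the 10 h before added 3.2 points. If the gains keep shrinking in that proportion, the next 10 h adds 0.11 points, giving 18.0 %.

5. Catalyst: the entry that closes the books is the turnover number N, the moles of product made per mole of catalyst charged. The last reading of the north-west run gives N = 52.6 at 50 °C, and the last reading of the north-east run gives 43.2 at 45 °C, each with the scatter of its reading.

6. Remedies: the reckoning here commits to 17.9 % now. It assumes that a charge of catalyst has used up its count, so removing product, adding partner, waiting and heating each stay below 2 points. A fresh charge, spending N again, gains 18 points.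

The forecast gave 18 %, 18.4 % after noon, 18.7 % after winter and autumn as best, in its words “Fresh catalyst restarts the reaction, giving about 8 points”, where the reckoning here gives 18 points.

The flask gives 17.9 %, 18.0 % after noon and 18.2 % after winter, and autumn gains 16 points.

    coupling partner + free catalyst → catalyst intermediate A (k = 61000 /M/h, Ea = 58.0 kJ/mol)
    catalyst intermediate C → free catalyst + product (k = 3400 /h, Ea = 90.0 kJ/mol)
    starting material + catalyst intermediate B ⇌ catalyst intermediate C (K = 64.0 /M, k = 9700 /M/h, Ea = 58.0 kJ/mol, ΔH = −44.0 kJ/mol)
    catalyst intermediate A + capture agent → trapped intermediate (k = 500 /M/h, Ea = 49.0 kJ/mol)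
    free catalyst → spent catalyst (k = 4.80 × 10⁻⁵ /h, Ea = 128 kJ/mol)
    catalyst intermediate A → catalyst intermediate B (k = 9.70 /h, Ea = 82.0 kJ/mol)
    (constants at 50 °C)

At 30.0 h, catalyst intermediate A passes on to catalyst intermediate B 58 times as fast as capture agent takes it, and N reads 52.6. There the trapped intermediate holds 99.1 % of the catalyst charged, and free catalyst holds 0.0196 %. The flask charged with 5.0 mM of starting material ends at 69.8 %, which is 51.3 turnovers, against 71.6 % reckoned from N.

The numbers in the tables come from a simulation for an exercise.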